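**Retrosynthetic overview**
- The C2-symmetric C40 polyene is cut at both C7=C8 bonds: 2 × (R)-α-cyclogeranyl tetrazolyl sulfone (C10) + crocetindialdehyde (C20), joined by a two-directional Julia–Kocienski olefination.
- The sulfone comes from (R)-α-cyclogeraniol. Its C6–C7 bond, its only stereocentre and its C4=C5 alkene arise together in a suprafacial Still–Wittig [2,3]-sigmatropic rearrangement of the stannylmethyl ether of (S)-2,4,4-trimethylcyclohex-2-en-1-ol.
- That allylic alcohol comes from a Wharton transposition of (2S,3S)-2,3-epoxy-2,6,6-trimethylcyclohexanone.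
- The epoxy ketone comes from (S)-(+)-carvone: gem-dimethylation, epoxidation directed by the isopropenyl group, then excision of that group. Chirality is relayed C5 → oxirane → carbinol → C6.
- No ring is built. Both cyclohexene rings are the carvone ring carried through.

Assumption: crocetindialdehyde (CAS 502-70-5) and tributyl(iodomethyl)stannane are taken as catalogue chemicals.

**Step 1**
Reactants: 1 (S)-(+)-carvone
Product: 3 (5R)-2,6,6-trimethyl-5-(prop-1-en-2-yl)cyclohex-2-en-1-one (6,6-dimethylcarvone), via 6-methylcarvone 2 (not isolated)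
Conditions: LDA (1.1 equiv), THF, −78 °C; MeI (1.1 equiv), → 0 °C; recool to −78 °C, LDA (1.3 equiv); MeI (2 equiv), → rt
Reagents that add atoms: iodomethane CI
Why: Two successive kinetic α′-enolate alkylations (LDA forms only the cross-conjugated C6 enolate) install the future gem-dimethyl carbon without touching the C5 stereocentre bought with carvone.

**Step 2**
Reactants: 3 6,6-dimethylcarvone
Product: 4 (1S,4R,6S)-1,3,3-trimethyl-4-(prop-1-en-2-yl)-7-oxabicyclo[4.1.0]heptan-2-one (oxirane trans to isopropenyl)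
Conditions: 30% H2O2 (3 equiv), aq NaOH (0.3 equiv), MeOH, 0 °C → rt; chromatography to remove the minor cis-epoxide
Reagents that add atoms: hydrogen peroxide OO
Why: Weitz–Scheffer nucleophilic epoxidation touches only the electron-poor enone C=C, and hydroperoxide adds axially to C3 anti to the C5 isopropenyl group, so the carvone stereocentre sets both oxirane carbons (the minor cis isomer is removed here because it would become the enantiomer after step 3).

**Step 3**
Reactants: 4 trans-epoxide of 6,6-dimethylcarvone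
Product: 6 (1S,6S)-1,3,3-trimethyl-7-oxabicyclo[4.1.0]heptan-2-one, via methoxy hydroperoxide 5 (not isolated)
Conditions: O3, MeOH, −78 °C, Ar purge; then PhSH (1.5 equiv), FeSO4·7H2O (1.2 equiv), −78 °C → rt
Reagents that add atoms: none
Why: In this hydrodealkenylative C(sp3)–C(sp2) fragmentation, Criegee ozonolysis in MeOH gives the α-methoxy hydroperoxide, Fe(II) turns it into an alkoxy radical whose β-scission expels methyl acetate, and the secondary ring radical is capped by the very fast H-donor PhSH before any 1,2-acyl shift, leaving the two oxirane carbons as the only carriers of chirality.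

**Step 4**
Reactants: 6 (1S,6S)-epoxy ketone
Product: 8 (1S)-2,4,4-trimethylcyclohex-2-en-1-ol, via epoxy hydrazone 7 (not isolated)
Conditions: N2H4·H2O (3 equiv), AcOH (0.5 equiv), MeOH, 0 °C → rt
Reagents that add atoms: none
Why: In the Wharton transposition the epoxy hydrazone opens to a hydroxy vinyldiazene that loses N2, which places the alkene between the former carbonyl carbon and the methyl-bearing carbon while the secondary C–O bond is never broken, so the carbinol is the single (S)-enantiomer.

**Step 5**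
Reactants: 8 (1S)-2,4,4-trimethylcyclohex-2-en-1-ol
Product: 9 tributyl({[(1S)-2,4,4-trimethylcyclohex-2-en-1-yl]oxy}methyl)stannane
Conditions: KH (1.3 equiv), THF, 0 °C; Bu3SnCH2I (1.1 equiv), 18-crown-6 (cat.), rt
Reagents that add atoms: tributyl(iodomethyl)stannane CCCC[Sn](CI)(CCCC)CCCC
Why: Williamson etherification of the potassium alkoxide with the reactive primary iodide proceeds at oxygen only, so the carbinol stereocentre is untouched.

**Step 6 (key step)**
Reactants: 9 stannylmethyl ether
Product: 11 [(1R)-2,6,6-trimethylcyclohex-2-en-1-yl]methanol ((R)-α-cyclogeraniol), via alkoxymethyllithium 10 (not isolated)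
Conditions: n-BuLi (1.3 equiv), THF, −78 °C → −20 °C; H2O quench
Reagents that add atoms: none
Why: In the Still–Wittig [2,3]-sigmatropic rearrangement, Sn–Li exchange frees an unstabilised α-alkoxy carbanion that bonds to the alkene terminus through a five-membered envelope transition state on the ring face bearing the C–O bond (suprafacial 1,3-chirality transfer), which creates the C6–C7 bond, the (R)-stereocentre next to the gem-dimethyl carbon and the C4=C5 alkene in one event.

**Step 7**
Reactants: 11 (R)-α-cyclogeraniol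
Product: 13 1-phenyl-5-({[(1R)-2,6,6-trimethylcyclohex-2-en-1-yl]methyl}sulfonyl)-1H-tetrazole, via tetrazolyl sulfide 12 (not isolated)
Conditions: 1-phenyl-1H-tetrazole-5-thiol (1.3 equiv), PPh3 (1.3 equiv), DIAD (1.3 equiv), THF, 0 °C → rt; then EtOH, (NH4)6Mo7O24·4H2O (10 mol %), 30% H2O2 (10 equiv), 0 °C → rt
Reagents that add atoms: 1-phenyl-1H-tetrazole-5-thiol Sc1nnnn1-c1ccccc1; hydrogen peroxide OO
Why: Mitsunobu thioetherification at the primary carbinol is followed in the same flask by molybdate-catalysed sulfide-to-sulfone oxidation, which is much faster than epoxidation of the hindered trisubstituted alkene and does not involve C6.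

**Step 8**
Reactants: 13 (R)-α-cyclogeranyl PT-sulfone (2.4 equiv); 14 crocetindialdehyde, (all-E)-2,6,11,15-tetramethylhexadeca-2,4,6,8,10,12,14-heptaenedial (1 equiv)
Product: 16 (6R,6'R)-ε,ε-carotene, via 8'-apo-ε-caroten-8'-al 15 (not isolated)
Conditions: 13, KHMDS (2.3 equiv), THF, −78 °C, 30 min; 14 in THF, −78 °C → rt, Ar, dark; H2O; crude polyene with I2 (1 mol %), heptane, daylight, rt; crystallise (CH2Cl2/MeOH)
Reagents that add atoms: none
Why: Two-directional Julia–Kocienski olefination (addition, Smiles rearrangement, loss of SO2 and tetrazolonate) of the bulky β-branched potassium sulfonyl carbanion favours the E-C7=C8 bonds, the non-acidic C6–H is not epimerised, and the iodine-catalysed equilibration funnels residual 7Z isomers to the crystalline all-E compound.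

**Compound list**
1 | (S)-(+)-carvone, (5S)-2-methyl-5-(prop-1-en-2-yl)cyclohex-2-en-1-one | CC1=CC[C@@H](CC1=O)C(C)=C | starting material
2 | (5S,6RS)-2,6-dimethyl-5-(prop-1-en-2-yl)cyclohex-2-en-1-one (6-methylcarvone) | CC1=CC[C@@H](C(C)C1=O)C(C)=C | intermediate
3 | (5R)-2,6,6-trimethyl-5-(prop-1-en-2-yl)cyclohex-2-en-1-one | CC1=CC[C@@H](C(C)(C)C1=O)C(C)=C | intermediate
4 | (1S,4R,6S)-1,3,3-trimethyl-4-(prop-1-en-2-yl)-7-oxabicyclo[4.1.0]heptan-2-one | C[C@]12O[C@H]1C[C@H](C(C)=C)C(C)(C)C2=O | intermediate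
5 | (1S,4S,6S)-4-(1-hydroperoxy-1-methoxyethyl)-1,3,3-trimethyl-7-oxabicyclo[4.1.0]heptan-2-one (epimers at the peroxy carbon) | C[C@]12O[C@H]1C[C@H](C(C)(OC)OO)C(C)(C)C2=O | intermediate
6 | (1S,6S)-1,3,3-trimethyl-7-oxabicyclo[4.1.0]heptan-2-one | C[C@]12O[C@H]1CCC(C)(C)C2=O | intermediate
7 | hydrazone of 6 (oxirane unchanged) | C[C@]12O[C@H]1CCC(C)(C)C2=NN | intermediate
8 | (1S)-2,4,4-trimethylcyclohex-2-en-1-ol | CC1=CC(C)(C)CC[C@@H]1O | intermediate
9 | tributyl({[(1S)-2,4,4-trimethylcyclohex-2-en-1-yl]oxy}methyl)stannane | CC1=CC(C)(C)CC[C@@H]1OC[Sn](CCCC)(CCCC)CCCC | intermediate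
10 | ({[(1S)-2,4,4-trimethylcyclohex-2-en-1-yl]oxy}methyl)lithium | CC1=CC(C)(C)CC[C@@H]1OC[Li] | intermediate
11 | [(1R)-2,6,6-trimethylcyclohex-2-en-1-yl]methanol, (R)-α-cyclogeraniol | CC1=CCCC(C)(C)[C@H]1CO | intermediate
12 | 1-phenyl-5-({[(1R)-2,6,6-trimethylcyclohex-2-en-1-yl]methyl}sulfanyl)-1H-tetrazole | CC1=CCCC(C)(C)[C@H]1CSc1nnnn1-c1ccccc1 | intermediate
13 | 1-phenyl-5-({[(1R)-2,6,6-trimethylcyclohex-2-en-1-yl]methyl}sulfonyl)-1H-tetrazole | CC1=CCCC(C)(C)[C@H]1CS(=O)(=O)c1nnnn1-c1ccccc1 | intermediate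
14 | crocetindialdehyde (8,8'-diapocarotene-8,8'-dial, all-E) | O=C/C(C)=C/C=C/C(C)=C/C=C/C=C(C)/C=C/C=C(C)/C=O | starting material
15 | (6R)-8'-apo-ε-caroten-8'-al (all-E) | CC1=CCCC(C)(C)[C@H]1/C=C/C(C)=C/C=C/C(C)=C/C=C/C=C(C)/C=C/C=C(C)/C=O | intermediate
16 | (6R,6'R)-ε,ε-carotene (all-E) | CC1=CCCC(C)(C)[C@H]1/C=C/C(C)=C/C=C/C(C)=C/C=C/C=C(C)/C=C/C=C(C)/C=C/[C@H]1C(C)=CCCC1(C)C | target

**Totals**
Total step count: 8. Longest linear sequence: 8 (1 → 16). Compound 14 is bought and enters in the last step.

**Steps most likely to fail**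

Step 3. The thiol/iron medium may open the epoxy ketone, or the ring radical may rearrange. The fallback sets out from 4 and comes back at 6.
- The same ozonolysis in MeOH is followed by decomposition of the hydroperoxide with Cu(OAc)2/FeSO4, with no thiol present.
- Cu(II) oxidises the ring radical to an alkene. Only one regioisomer is possible, because the other neighbour is quaternary. This gives (1S,6S)-1,3,3-trimethyl-7-oxabicyclo[4.1.0]hept-4-en-2-one F1.
- Diimide (dipotassium azodicarboxylate, AcOH, MeOH) then saturates the cis-disubstituted alkene without hydrogenolysis of the allylic oxirane and delivers 6.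

Step 4. Hydrazone formation may be too slow at a ketone flanked by two fully substituted carbons. The fallback sets out from 6 and comes back at 8.
- NaBH4 in MeOH reduces the ketone to (1R,2RS,6S)-1,3,3-trimethyl-7-oxabicyclo[4.1.0]heptan-2-ol F2. The carbinol configuration is irrelevant.
- MsCl/Et3N gives (1S,2RS,6S)-1,3,3-trimethyl-7-oxabicyclo[4.1.0]heptan-2-yl methanesulfonate F3.
- Dissolving-metal reductive elimination (Na, liquid NH3, THF, −78 °C) expels mesylate and opens the oxirane. This gives 8 with the same intact C–O stereocentre.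

Step 8. Likely problems are the low solubility of 14 at low temperature, incomplete second olefination and modest E/Z ratio with an enal. The fallback sets out from 11 and comes back at 16 by the C15 + C10 + C15 Wittig scheme.
- Dess–Martin oxidation gives (1R)-2,6,6-trimethylcyclohex-2-ene-1-carbaldehyde F4.
- The base-free stabilised ylide Ph3P=CHC(O)CH3 in warm toluene gives (R)-α-ionone F5.
- Vinylmagnesium bromide gives (1E)-3-methyl-1-[(1R)-2,6,6-trimethylcyclohex-2-en-1-yl]penta-1,4-dien-3-ol F6.
- PPh3·HBr in MeOH gives, with allylic transposition, [(2E,4E)-3-methyl-5-[(1R)-2,6,6-trimethylcyclohex-2-en-1-yl]penta-2,4-dien-1-yl]triphenylphosphonium bromide F7.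
- Two equivalents of F7 with NaOMe and purchased 2,7-dimethylocta-2,4,6-trienedial (O=C/C(C)=C/C=C/C=C(C)/C=O) give 16 after the same iodine equilibration and crystallisation.

**Further compounds**
F1 | step 3 | (1S,6S)-1,3,3-trimethyl-7-oxabicyclo[4.1.0]hept-4-en-2-one | C[C@]12O[C@H]1C=CC(C)(C)C2=O
F2 | step 4 | (1R,2RS,6S)-1,3,3-trimethyl-7-oxabicyclo[4.1.0]heptan-2-ol | C[C@]12O[C@H]1CCC(C)(C)C2O
F3 | step 4 | (1S,2RS,6S)-1,3,3-trimethyl-7-oxabicyclo[4.1.0]heptan-2-yl methanesulfonate | C[C@]12O[C@H]1CCC(C)(C)C2OS(C)(=O)=O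
F4 | step 8 | (1R)-2,6,6-trimethylcyclohex-2-ene-1-carbaldehyde, (R)-α-cyclocitral | CC1=CCCC(C)(C)[C@H]1C=O
F5 | step 8 | (R)-α-ionone, (3E)-4-[(1R)-2,6,6-trimethylcyclohex-2-en-1-yl]but-3-en-2-one | CC1=CCCC(C)(C)[C@H]1/C=C/C(C)=O
F6 | step 8 | (1E)-3-methyl-1-[(1R)-2,6,6-trimethylcyclohex-2-en-1-yl]penta-1,4-dien-3-ol (C3 epimers) | CC1=CCCC(C)(C)[C@H]1/C=C/C(C)(O)C=C
F7 | step 8 | [(2E,4E)-3-methyl-5-[(1R)-2,6,6-trimethylcyclohex-2-en-1-yl]penta-2,4-dien-1-yl]triphenylphosphonium bromide | CC1=CCCC(C)(C)[C@H]1/C=C/C(C)=C/C[P+](c1ccccc1)(c1ccccc1)c1ccccc1.[Br-]
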